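The key step exploits the cyclohexene ring (C3a–C4=C5–C6–C7–C7a of the hydrindanone; C4 methylated, C6 styryl-bearing, C7 carboxyl-bearing): it is a Diels–Alder retron whose diene is cut at its central C4–C5 bond. One operation, a Stille coupling of an acyclic vinyl iodide (C4) with a dienylstannane (C5), makes that bond and thereby releases an all-E tetraenal that cyclises in the same flask. The new C4–C5 link becomes the ring alkene while C6–C7 and C3a–C7a close, creating both vicinal quaternary carbons and the trans ring fusion under control of the C1 and C3 stereocentres. The precursors are a hydroxy iodo-enal, with the C2 carbinol as ketone surrogate, and a styryl-substituted vinylstannane.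

Key step: step 11

Remark on atom labels: hydrindanone numbering is used throughout: C1 ethyl-bearing CH, C2 carbonyl (a carbinol until the last step), C3 methyl-bearing CH, C3a and C7a ring-fusion carbons, C4=C5 ring alkene, C6 styryl-bearing and C7 carboxyl-bearing quaternary carbons.
Assumption: 2-(triphenylphosphoranylidene)butanal is taken as a purchasable stabilised ylide. The C2 carbinol configuration is free because it is oxidised at the end; the one chosen (hydroxyl trans to the C7a–C7 bond) cannot form a lactol or lactone with the C7 carbonyl group.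

Step 1
Reactants: 1 but-3-yn-2-ol (one enantiomer)
Product: 2 but-3-yn-2-yl methanesulfonate
Conditions: MsCl, Et3N, CH2Cl2, −78 → 0 °C
Reagents that add atoms: methanesulfonyl chloride CS(=O)(=O)Cl
Why: O-sulfonylation (mesylation) leaves the stereocentre untouched and installs the leaving group for the SN2′ displacement.

Step 2
Reactants: 2 but-3-yn-2-yl methanesulfonate
Product: 3 tributyl(buta-1,2-dien-1-yl)stannane
Conditions: Bu3SnH, LiN(iPr)2, THF, 0 °C; CuBr·SMe2, −78 °C; then 2, −78 °C
Reagents that add atoms: tributyltin hydride CCCC[SnH](CCCC)CCCC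
Why: Anti SN2′ displacement of the propargylic mesylate by the stannylcopper reagent (propargylic substitution with an organocopper) should transfer the central chirality of 2 into the axial chirality of the allene.

Step 3
Reactants: 3 tributyl(buta-1,2-dien-1-yl)stannane of the enantiomeric series that gives the (3R,4S)-alcohol; 4 2-methylidenebutanal (2-ethylacrolein)
Product: 5 (3R,4S)-2-ethyl-4-methylhex-1-en-5-yn-3-ol
Conditions: BF3·OEt2 (1.5 equiv), CH2Cl2, −78 °C
Reagents that add atoms: none
Why: Lewis acid promoted SE2′ addition of the allenylstannane (allenylstannane propargylation) fixes the methyl-bearing carbon by attack anti to tin (axial-to-central transfer) and the carbinol carbon by the syn preference of the open antiperiplanar transition state.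

Step 4
Reactants: 5 (3R,4S)-2-ethyl-4-methylhex-1-en-5-yn-3-ol
Product: 7 (3R,4S)-2-ethyl-4-methylhept-1-en-5-yn-3-ol, via dilithio alkoxide-acetylide 6 (not isolated)
Conditions: n-BuLi (2.1 equiv), THF, −78 → −20 °C; MeI (1.05 equiv), −78 → 0 °C; H2O
Reagents that add atoms: iodomethane CI
Why: Acetylide alkylation: one equivalent of MeI is taken up by the more nucleophilic acetylide carbon of the dianion while the lithium alkoxide stays inert at low temperature, and no stereocentre is touched.

Step 5
Reactants: 7 (3R,4S)-2-ethyl-4-methylhept-1-en-5-yn-3-ol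
Product: 9 (3R,4S,5E)-2-ethyl-6-iodo-4-methylhepta-1,5-dien-3-ol, via alkenylzirconocene 8 (not isolated)
Conditions: Cp2Zr(H)Cl (3 equiv), THF, 25–45 °C; then I2, 0 °C
Reagents that add atoms: iodine II
Why: Syn hydrozirconation with excess reagent places zirconium on the less hindered methyl-bearing alkyne carbon and iodinolysis with retention gives the E vinyl iodide (hydrozirconation–iodination); the 1,1-disubstituted alkene reacts far more slowly.

Step 6
Reactants: 9 (3R,4S,5E)-2-ethyl-6-iodo-4-methylhepta-1,5-dien-3-ol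
Product: 11 (2S,3R,4S,5E)-2-ethyl-6-iodo-4-methylhept-5-ene-1,3-diol, via B-alkyl-9-BBN adduct 10 (not isolated)
Conditions: 9-BBN (2.5 equiv), THF, 0 → 25 °C; then NaOH, H2O2, H2O, 0 → 25 °C
Reagents that add atoms: hydrogen peroxide OO
Why: Hydroboration–oxidation of the allylic alcohol: in the conformer with the carbinol hydrogen nearly eclipsing the alkene, 9-BBN should add anti to the branched alkyl residue and set the ethyl-bearing centre anti to the hydroxyl, with the trisubstituted vinyl iodide inert.

Step 7
Reactants: 11 (2S,3R,4S,5E)-2-ethyl-6-iodo-4-methylhept-5-ene-1,3-diol; 12 2-(triphenylphosphoranylidene)butanal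
Product: 14 (2E,4S,5R,6S,7E)-2,4-diethyl-5-hydroxy-8-iodo-6-methylnona-2,7-dienal, via hydroxy aldehyde 13 (not isolated)
Conditions: TEMPO (10 mol %), PhI(OAc)2, CH2Cl2, 25 °C; NaHCO3 wash; crude aldehyde + ylide, toluene, 80 °C
Reagents that add atoms: none
Why: Nitroxyl-catalysed oxidation takes the primary alcohol in preference to the hindered secondary one, and the Wittig reaction of the formyl-stabilised ylide should give the E trisubstituted enal without touching the stereocentres.

Step 8
Reactants: 4 2-methylidenebutanal (2-ethylacrolein)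
Product: 16 (2E)-3-bromo-2-ethylprop-2-enal, via dibromo aldehyde 15 (not isolated)
Conditions: Br2, CH2Cl2, −78 → 0 °C; then Et3N, 0 → 25 °C
Reagents that add atoms: bromine BrBr
Why: Bromination–dehydrobromination: amine-induced loss of HBr through the more acidic CH2Br hydrogen should give the conjugated β-bromo enal, the E isomer (bromine trans to formyl) being the thermodynamically preferred one.

Step 9
Reactants: 16 (2E)-3-bromo-2-ethylprop-2-enal; 17 diethyl benzylphosphonate
Product: 19 [(1E,3E)-4-bromo-3-ethylbuta-1,3-dien-1-yl]benzene, via sodium phosphonate carbanion 18 (not isolated)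
Conditions: NaN(SiMe3)2, THF, −78 °C; then 16, −78 → 25 °C
Reagents that add atoms: none
Why: Horner–Wadsworth–Emmons olefination with the benzylphosphonate anion is E-selective for the new styryl alkene and leaves the vinyl bromide geometry intact.

Step 10
Reactants: 19 [(1E,3E)-4-bromo-3-ethylbuta-1,3-dien-1-yl]benzene
Product: 21 tributyl[(1E,3E)-2-ethyl-4-phenylbuta-1,3-dien-1-yl]stannane, via dienyllithium 20 (not isolated)
Conditions: t-BuLi (2.1 equiv), Et2O, −78 °C; Bu3SnCl, −78 → 25 °C
Reagents that add atoms: tributyltin chloride CCCC[Sn](Cl)(CCCC)CCCC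
Why: Bromine–lithium exchange and stannylation of the vinyllithium both proceed with retention of alkene geometry (halogen–metal exchange/stannylation).

Step 11
Reactants: 14 (2E,4S,5R,6S,7E)-2,4-diethyl-5-hydroxy-8-iodo-6-methylnona-2,7-dienal; 21 tributyl[(1E,3E)-2-ethyl-4-phenylbuta-1,3-dien-1-yl]stannane
Product: 23 (1S,2R,3S,3aR,4R,5S,7aR)-3,4,5-triethyl-2-hydroxy-1,7-dimethyl-5-[(E)-2-phenylethenyl]-2,3,3a,4,5,7a-hexahydro-1H-indene-4-carbaldehyde, via tetraenal 22 (not isolated)
Conditions: Pd2(dba)3 (5 mol %), AsPh3 (20 mol %), CuI (10 mol %), BHT, degassed NMP, 25 °C; then 60–80 °C in the same flask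
Reagents that add atoms: none
Why: Zerovalent palladium inserts into the C–I bond of 14, copper-assisted transmetalation from 21 and reductive elimination forge the C4–C5 σ-bond with retention at both alkenes, which completes the all-E diene C3a=C4–C5=C6 next to the enal and sets off a type 1 intramolecular Diels–Alder reaction in which C4–C5 becomes the ring alkene while C6–C7 and C3a–C7a form. The closest known reaction type is the domino Stille coupling/intramolecular Diels–Alder cascade. The cyclohexene closes by suprafacial [4+2] cycloaddition, and the cyclopentane closes at the same time because the three-atom tether C3–C2–C1 is bridged by the C3a–C7a bond, giving the fused bicyclo[4.3.0] skeleton. C6 and C7 follow from the alkene geometries (styryl outside on the diene terminus, E enal) and the formyl-endo transition state, which also makes the ring fusion trans; the absolute face is set by C1 and C3, whose hydrogens eclipse the neighbouring trisubstituted alkenes (A(1,3) strain) so that ethyl and methyl point away from the forming ring. The step needs endo over exo selectivity and a single diene face: the trans relationship of the C1 ethyl and C3 methyl groups fits only the trans-fused endo transition state, so the two stereocentres should reinforce each other. Coupling must outrun protodestannylation of 21, which the absence of acidic groups other than the hydroxyl and the copper co-catalyst should secure.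

Step 12
Reactants: 23 (1S,2R,3S,3aR,4R,5S,7aR)-3,4,5-triethyl-2-hydroxy-1,7-dimethyl-5-[(E)-2-phenylethenyl]-2,3,3a,4,5,7a-hexahydro-1H-indene-4-carbaldehyde
Product: 24 (1S,2R,3S,3aR,4R,5S,7aR)-3,4,5-triethyl-2-hydroxy-1,7-dimethyl-5-[(E)-2-phenylethenyl]-2,3,3a,4,5,7a-hexahydro-1H-indene-4-carboxylic acid
Conditions: NaClO2, NaH2PO4, 2-methylbut-2-ene, t-BuOH/H2O, 25 °C
Reagents that add atoms: sodium chlorite [Na+].[O-]Cl=O
Why: Pinnick oxidation converts even a neopentyl aldehyde into the acid under buffered conditions, with 2-methylbut-2-ene scavenging HOCl to protect the alkenes and the secondary alcohol left untouched.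

Step 13
Reactants: 24 (1S,2R,3S,3aR,4R,5S,7aR)-3,4,5-triethyl-2-hydroxy-1,7-dimethyl-5-[(E)-2-phenylethenyl]-2,3,3a,4,5,7a-hexahydro-1H-indene-4-carboxylic acid
Product: 25 (1S,3S,3aR,4R,5S,7aR)-3,4,5-triethyl-1,7-dimethyl-2-oxo-5-[(E)-2-phenylethenyl]-2,3,3a,4,5,7a-hexahydro-1H-indene-4-carboxylic acid
Conditions: Dess–Martin periodinane, CH2Cl2, 0 → 25 °C
Reagents that add atoms: none
Why: Dess–Martin oxidation of the secondary alcohol gives the ketone under near-neutral conditions in the presence of the free acid; C1 and C3 already hold the thermodynamically preferred configuration (each substituent trans to its ring neighbour), so no epimerisation is expected.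

Compound list
1 | but-3-yn-2-ol (one enantiomer; the structures do not show the hand of 1–3) | CC(O)C#C | starting material
2 | but-3-yn-2-yl methanesulfonate | CC(OS(C)(=O)=O)C#C | intermediate
3 | tributyl(buta-1,2-dien-1-yl)stannane | [H]C([Sn](CCCC)(CCCC)CCCC)=C=C([H])C | intermediate
4 | 2-methylidenebutanal (2-ethylacrolein) | CCC(=C)C=O | starting material
5 | (3R,4S)-2-ethyl-4-methylhex-1-en-5-yn-3-ol | CCC(=C)[C@H](O)[C@@H](C)C#C | intermediate
6 | dilithio derivative of 5 (lithium alkoxide, lithium acetylide) | CCC(=C)[C@H](O[Li])[C@@H](C)C#C[Li] | intermediate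
7 | (3R,4S)-2-ethyl-4-methylhept-1-en-5-yn-3-ol | CCC(=C)[C@H](O)[C@@H](C)C#CC | intermediate
8 | E-alkenylzirconocene chloride from 7 (zirconium on the methyl-bearing alkene carbon, hydroxyl as zirconocene alkoxide) | CCC(=C)[C@H](O[Zr](Cl)(C1C=CC=C1)C1C=CC=C1)[C@@H](C)/C=C(\C)[Zr](Cl)(C1C=CC=C1)C1C=CC=C1 | intermediate
9 | (3R,4S,5E)-2-ethyl-6-iodo-4-methylhepta-1,5-dien-3-ol | CCC(=C)[C@H](O)[C@@H](C)/C=C(\C)I | intermediate
10 | B-alkyl-9-borabicyclo[3.3.1]nonane adduct of 9 (boron on the former =CH2 carbon, configuration as in 11) | CC[C@@H](CB1C2CCCC1CCC2)[C@H](O)[C@@H](C)/C=C(\C)I | intermediate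
11 | (2S,3R,4S,5E)-2-ethyl-6-iodo-4-methylhept-5-ene-1,3-diol | CC[C@@H](CO)[C@H](O)[C@@H](C)/C=C(\C)I | intermediate
12 | 2-(triphenylphosphoranylidene)butanal | CCC(C=O)=P(c1ccccc1)(c1ccccc1)c1ccccc1 | starting material
13 | (2R,3R,4S,5E)-2-ethyl-3-hydroxy-6-iodo-4-methylhept-5-enal | CC[C@@H](C=O)[C@H](O)[C@@H](C)/C=C(\C)I | intermediate
14 | (2E,4S,5R,6S,7E)-2,4-diethyl-5-hydroxy-8-iodo-6-methylnona-2,7-dienal | CC[C@@H](/C=C(\CC)C=O)[C@H](O)[C@@H](C)/C=C(\C)I | intermediate
15 | 2-bromo-2-(bromomethyl)butanal (racemic) | CCC(Br)(CBr)C=O | intermediate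
16 | (2E)-3-bromo-2-ethylprop-2-enal | Br/C=C(\CC)C=O | intermediate
17 | diethyl benzylphosphonate | CCOP(=O)(Cc1ccccc1)OCC | starting material
18 | sodium [diethoxyphosphoryl(phenyl)methanide] | CCOP(=O)([CH-]c1ccccc1)OCC.[Na+] | intermediate
19 | [(1E,3E)-4-bromo-3-ethylbuta-1,3-dien-1-yl]benzene | Br/C=C(\CC)/C=C/c1ccccc1 | intermediate
20 | [(1E,3E)-2-ethyl-4-phenylbuta-1,3-dien-1-yl]lithium | [Li]/C=C(\CC)/C=C/c1ccccc1 | intermediate
21 | tributyl[(1E,3E)-2-ethyl-4-phenylbuta-1,3-dien-1-yl]stannane | CCCC[Sn](CCCC)(CCCC)/C=C(\CC)/C=C/c1ccccc1 | intermediate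
22 | (2E,4S,5R,6S,7E,9E,11E)-2,4,10-triethyl-5-hydroxy-6,8-dimethyl-12-phenyldodeca-2,7,9,11-tetraenal | CC[C@@H](/C=C(\CC)C=O)[C@H](O)[C@@H](C)/C=C(\C)/C=C(\CC)/C=C/c1ccccc1 | intermediate
23 | (1S,2R,3S,3aR,4R,5S,7aR)-3,4,5-triethyl-2-hydroxy-1,7-dimethyl-5-[(E)-2-phenylethenyl]-2,3,3a,4,5,7a-hexahydro-1H-indene-4-carbaldehyde | CC[C@@H]1[C@H](O)[C@@H](C)[C@@H]2C(C)=C[C@@](/C=C/c3ccccc3)(CC)[C@](CC)(C=O)[C@H]21 | intermediate
24 | (1S,2R,3S,3aR,4R,5S,7aR)-3,4,5-triethyl-2-hydroxy-1,7-dimethyl-5-[(E)-2-phenylethenyl]-2,3,3a,4,5,7a-hexahydro-1H-indene-4-carboxylic acid | CC[C@@H]1[C@H](O)[C@@H](C)[C@@H]2C(C)=C[C@@](/C=C/c3ccccc3)(CC)[C@](CC)(C(=O)O)[C@H]21 | intermediate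
25 | (1S,3S,3aR,4R,5S,7aR)-3,4,5-triethyl-1,7-dimethyl-2-oxo-5-[(E)-2-phenylethenyl]-2,3,3a,4,5,7a-hexahydro-1H-indene-4-carboxylic acid | CC[C@@H]1C(=O)[C@@H](C)[C@@H]2C(C)=C[C@@](/C=C/c3ccccc3)(CC)[C@](CC)(C(=O)O)[C@H]21 | target

Total step count: 13
Longest linear sequence: 10 steps (steps 1–7, 11, 12 and 13)

Steps most likely to fail

Step 11. The cross-coupling may lose to protodestannylation or homocoupling of the stannane, and the uncatalysed cycloaddition may show insufficient endo or facial selectivity at the temperature the coupling needs. The fallback separates the two events and puts the cycloaddition under catalyst control. It sets out from 14: Luche reduction (NaBH4, CeCl3, MeOH, 0 °C) gives (2E,4S,5R,6S,7E)-2,4-diethyl-8-iodo-6-methylnona-2,7-diene-1,5-diol F1. Stille coupling of F1 with 21 under the conditions of step 11 at 25 °C then gives the unactivated, isolable (2E,4S,5R,6S,7E,9E,11E)-2,4,10-triethyl-6,8-dimethyl-12-phenyldodeca-2,7,9,11-tetraene-1,5-diol F2. MnO2 in CH2Cl2 oxidises only the allylic alcohol to tetraenal 22, which is cyclised at low temperature with Me2AlCl (2 equiv, the first consumed by the hydroxyl) or with an imidazolidinone salt for iminium activation. The fallback comes back to the route at 23.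

Step 3. The syn preference of the open transition state may erode with an α-branched enal, and the enal may oligomerise under BF3. The fallback replaces the allene chemistry by an auxiliary-controlled aldol and sets out from 4. The dibutylboron enolate of (R)-4-benzyl-3-propanoyloxazolidin-2-one F3 (Bu2BOTf, Et3N, CH2Cl2, −78 °C) adds to 4 in an Evans syn aldol reaction to give (R)-4-benzyl-3-[(2R,3R)-3-hydroxy-2-methyl-4-methylidenehexanoyl]oxazolidin-2-one F4. LiBH4 (THF, MeOH, 0 °C) removes the auxiliary to give (2S,3R)-2-methyl-4-methylidenehexane-1,3-diol F5. Selective oxidation of the primary alcohol (TEMPO, PhI(OAc)2) gives (2R,3R)-3-hydroxy-2-methyl-4-methylidenehexanal F6. Seyferth–Gilbert homologation with dimethyl (1-diazo-2-oxopropyl)phosphonate (K2CO3, MeOH, 0 °C) comes back to the route at 5.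

Step 8. HBr may be lost toward the ethyl group, giving the 2-(bromomethyl) enal, or an E/Z mixture of the bromo enal may form. The fallback builds the halo-alkene where only one elimination is possible. It does not use 4; it sets out from 17, kept as the olefination partner, together with purchased diethyl 2-ethylpropanedioate F7. NaH and CHI3 (Et2O, reflux) give diethyl 2-(diiodomethyl)-2-ethylpropanedioate F8. KOH in aqueous ethanol at reflux (saponification, decarboxylation, loss of iodide) gives (2E)-2-ethyl-3-iodoprop-2-enoic acid F9. LiAlH4 (Et2O, 0 °C) gives (2E)-2-ethyl-3-iodoprop-2-en-1-ol F10, and MnO2 gives (2E)-2-ethyl-3-iodoprop-2-enal F11. Olefination with 18 (from 17, as in step 9) gives [(1E,3E)-3-ethyl-4-iodobuta-1,3-dien-1-yl]benzene F12. Iodine–lithium exchange (t-BuLi, Et2O, −78 °C) gives 20, and Bu3SnCl brings the fallback back to the route at 21.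

Further compounds
F1 | step 11 | (2E,4S,5R,6S,7E)-2,4-diethyl-8-iodo-6-methylnona-2,7-diene-1,5-diol | CC[C@@H](/C=C(\CC)CO)[C@H](O)[C@@H](C)/C=C(\C)I
F2 | step 11 | (2E,4S,5R,6S,7E,9E,11E)-2,4,10-triethyl-6,8-dimethyl-12-phenyldodeca-2,7,9,11-tetraene-1,5-diol | CC[C@@H](/C=C(\CC)CO)[C@H](O)[C@@H](C)/C=C(\C)/C=C(\CC)/C=C/c1ccccc1
F3 | step 3 | (R)-4-benzyl-3-propanoyloxazolidin-2-one | CCC(=O)N1C(=O)OC[C@H]1Cc1ccccc1
F4 | step 3 | (R)-4-benzyl-3-[(2R,3R)-3-hydroxy-2-methyl-4-methylidenehexanoyl]oxazolidin-2-one | CCC(=C)[C@H](O)[C@@H](C)C(=O)N1C(=O)OC[C@H]1Cc1ccccc1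
F5 | step 3 | (2S,3R)-2-methyl-4-methylidenehexane-1,3-diol | CCC(=C)[C@H](O)[C@@H](C)CO
F6 | step 3 | (2R,3R)-3-hydroxy-2-methyl-4-methylidenehexanal | CCC(=C)[C@H](O)[C@@H](C)C=O
F7 | step 8 | diethyl 2-ethylpropanedioate | CCOC(=O)C(CC)C(=O)OCC
F8 | step 8 | diethyl 2-(diiodomethyl)-2-ethylpropanedioate | CCOC(=O)C(CC)(C(I)I)C(=O)OCC
F9 | step 8 | (2E)-2-ethyl-3-iodoprop-2-enoic acid | I/C=C(\CC)C(=O)O
F10 | step 8 | (2E)-2-ethyl-3-iodoprop-2-en-1-ol | I/C=C(\CC)CO
F11 | step 8 | (2E)-2-ethyl-3-iodoprop-2-enal | I/C=C(\CC)C=O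
F12 | step 8 | [(1E,3E)-3-ethyl-4-iodobuta-1,3-dien-1-yl]benzene | I/C=C(\CC)/C=C/c1ccccc1
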